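Count what each turn of the reaction costs before integrating anything, I told myself, and so I wrote the balance of the nucleophile for maple, ash and cedar, flasks that differ from the south-west run and from each other in their free base.

all flasks: electrophile 0.30 M

| run | nucleophile | free base | protic impurity | remark | time |
|---|---|---|---|---|---|
| south-west | 0.60 M | 0.16 M | 0.015 M | run made earlier |  |
| maple | 0.600 M | 0.240 M | 0.0150 M |  | 2.5 h |
| ash | 0.600 M | 0.360 M | 0.0150 M |  | 2.5 h |
| cedar | 0.600 M | 0.540 M | 0.0150 M |  | 2.5 h |

- south-west (time / min: electrophile / %, target / %): 6.00: 30, 71; 15.0: 16, 87; 30.0: 10, 93; 80.0: 1, 98

(standard deviation of a reading: 2 percentage points)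

- no earlier run changes the charge of free base; that part of a forecast is a guess

* part of the electrophile that has reacted at the end, maple
* part of the electrophile that has reacted at the end, ash
* part of the electrophile that has reacted at the end, cedar
* what raising the concentration of free base from its lowest to its highest value here does to the part of the electrophile that has reacted (changes below 5 percentage points count as none) (it falls / no change / it rises)

On paper the electrophile was the limiting reagent, at 0.30 M against 0.600 M of nucleophile, but I supposed that each turn sets free one acid, which a second nucleophile or the free base must bind, and that the protic impurity destroys its own amount of nucleophile. In my first extreme version the free base did nothing, each turn cost two nucleophile, and the electrophile stopped at 0.292 M, or 97.5% of the charge in each flask, since no free base enters that sum. In the second, each free base spared one nucleophile, which gave the ceiling, the electrophile that the charge pays for on this supposition: nucleophile plus free base, less the impurity, divided by two, 0.412 M for maple. That is more than the electrophile charged, and ash and cedar, with more free base than maple, stood higher still. I put the real flasks between complete consumption and that floor, a gap of 2.5 percentage points, less than the 5 points that counts as a change, so I expected no trend. Time looked sufficient, as the south-west run had 1% of its electrophile left at 80.0 min, with a scatter of 2 points, and these flasks ran about twice as long.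

The forecast gave 99.5%, 99.5% and 99.5%, with no change, holding that “the base is not needed stoichiometrically”. The flasks gave 99.6% in maple, 99.8% in ash and 99.9% in cedar, a result of no change, the change being 0.24 points.

    nucleophile + protic impurity → quenched reagent (k = 0.390 L mol⁻¹ s⁻¹)
    nucleophile + acid set free ⇌ protonated nucleophile, settled at all times (K = 2400 L mol⁻¹)
    acid set free → by-product carried off (k = 9.90 × 10⁻⁴ s⁻¹)
    2 electrophile → self-condensation product (k = 3.50 × 10⁻⁶ L mol⁻¹ s⁻¹)
    acid set free + free base ⇌ salt of the base (K = 520 L mol⁻¹, k = 0.00830 L mol⁻¹ s⁻¹)
    electrophile + nucleophile → acid set free + target (k = 0.0110 L mol⁻¹ s⁻¹)

Maple, with its ceiling of 0.412 M above its charge, ended with 8.06% of its nucleophile free and 84.5% of its free base. The neighbouring flask is maple with 0.51 M of electrophile, which puts the same ceiling below the charge, so the reckoning allowed 80.8% to react. That neighbouring flask gave 79.6%, with 1.2% of its nucleophile free. Its free base was not used up as the ceiling supposes: 48% of it stayed free, while by-product carried off reached 0.0959 M.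

All runs are calculated on assumed constants; noise was put on by code.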